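In a stirred vessel of constant volume, D goes on to X with Z present, and I want to follow a single molecule of D from the moment it enters.

| setting | dawn | noon | winter | Friday's | Wednesday's | Tuesday's | Monday's |
|---|---|---|---|---|---|---|---|
| D | 0.30 M | 0.20 M | 0.45 M | 0.30 M (fed, over 12 h) | 0.30 M | 0.30 M | 0.30 M |
| Z | 0.80 equiv | 0.80 equiv | 0.80 equiv | 0.800 equiv | 0.800 equiv (fed, over 12 h) | 0.800 equiv | 0.800 equiv |
| temperature | 5 °C | 20 °C | 5 °C | 20 °C |  |  | 20 °C |
| remark | run made earlier | run made earlier | run made earlier | all else is in the flask from the start; the feed brings no volume worth counting | the addition at 0 °C, then warmed to 20 °C; the feed brings no volume worth counting | everything together at the start at 0 °C, warmed to 20 °C at 12 h | everything together at the start |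
| time |  |  |  | 15 h | 15 h | 15 h | 15 h |

| run | time / h | X / % |
|---|---|---|
| dawn | 3.00 | 2 |
| dawn | 5.00 | 5 |
| dawn | 8.00 | 13 |
| dawn | 15.0 | 18 |
| dawn | 30.0 | 28 |
| noon | 1.00 | 11 |
| noon | 3.00 | 27 |
| noon | 6.00 | 41 |
| noon | 8.00 | 46 |
| noon | 12.0 | 56 |
| winter | 5.00 | 6 |
| winter | 10.0 | 11 |
| winter | 15.0 | 20 |
| winter | 20.0 | 25 |
| winter | 25.0 | 30 |

(readings scatter by 1.5 percentage points)

- the numbers in the tables scatter by 1.5 percentage points (one standard deviation)

* which flask leads in amount of X, in percent of the D charged ("all alike" within 1.5 percentage points) (Friday's / Wednesday's / Tuesday's / Monday's / all alike)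
* how much X is there at the end, in percent of the D charged: Friday's
* how much X is there at the end, in percent of the D charged: Wednesday's
* how much X is there at the end, in percent of the D charged: Tuesday's
* how much X is there at the end, in percent of the D charged: Monday's

Does a molecule feel its neighbours? Winter starts with D at 0.45 M against dawn's 0.30 M, a factor of 1.50 with Z rising in step, yet at 15.0 h their X stands in a ratio of 1.11. So the percent does not follow the concentration. I read these runs as first-order in D, and I assume that Z stays out of the pace, which makes Wednesday's slow Z equal to Tuesday's.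

What, then, is a cold hour worth? Noon holds 27% of X at 3.00 h, and dawn holds 28% at 30.0 h, so, as a reading with their scatter, I take an hour at 5 °C to count as 0.100 of an hour at 20 °C. If each degree multiplies the pace by the same factor, an hour at 0 °C counts as 0.0464.

How old is each molecule? In Tuesday's and Wednesday's, 3.00 h of warmth plus 12 h of cold come to 3.56 h. This is the warm age, the hours at 20 °C that a molecule's stay is worth. Read on the noon curve, that age gives 29.6% of X in both flasks. In Friday's the molecules enter evenly, so their mean warm age is 9.00 h, which reads as 48.5%. Monday's is the oldest at 15 h, and that age lies beyond noon's last reading, 56% at 12.0 h, so I put it first.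

The forecast, which also finds that “dawn and winter give the same percent versus time”, names Monday's and gives 56% for Friday's, 37% for Wednesday's, 67% for Monday's and, higher than my reckoning, 39% for Tuesday's.

The flasks give 47.9% for Friday's, 30.8% for Wednesday's, 30.8% for Tuesday's and 57.9% for Monday's, and Monday's leads.

    D → X (k = 0.00210 /min, Ea = 94.0 kJ/mol)
    X → Q (k = 5.20 × 10⁻⁴ /min, Ea = 90.0 kJ/mol)
    D ⇌ G (K = 0.230, k = 0.00370 /min, Ea = 103 kJ/mol, ΔH = 13.0 kJ/mol)
    G ⇌ L (K = 0.180, k = 7.60 × 10⁻⁴ /min, Ea = 87.0 kJ/mol, ΔH = 9.00 kJ/mol)
    (constants at 20 °C)

Tuesday's, at a warm age of 3.56 h, gives 30.8% of X where I read 29.6% from the noon curve. The neighbouring flask is Wednesday's with D at 0.12 M instead of 0.30 M, the equivalents of Z held. Its warm age contains no concentration, so it stays at 3.56 h, and my reading stays at 29.6%. That neighbouring flask gives 30.8% of X, with 53.0% of its charged D still there.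

The readings were generated by integration for substances that don't exist.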